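**Retrosynthetic overview**

1. Drimane numbering is used: ring A = C1–C5 and C10, ring B = C5–C10, C11 on C9, C12 on C8. The C5 tertiary hydroxyl lies δ to the C12 carbonyl through C6 and the C7=C8 bond, a vinylogous aldol retron. Ring B is therefore cut at C5–C6, giving a ring A C5 ketone whose C10 carries a C9 arm ending in a γ-bromo enoate (C12 ester, C8=C7, C6–Br).
2. Endgame: the C1 ester by acylation, the C11/C12 dialdehyde by Swern oxidation of the 11,12-diol, and the 1,5,11,12-tetraol by LiAlH4 reduction of the cyclised lactone ester.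
3. Repair within the strategy: in the cyclisation substrate O1 and C11 are joined as a γ-lactone (in place of a silyl ether and a methyl ester). The tether protects O1 and fixes the C9–C10 rotamer so that C6 can reach only the β face of C5 (trans fusion). It also removes the C11 ester onto which a cis-fused C5 alkoxide would lactonise.
4. Precursor assembly: the enone is converted into (3R)-3-silyloxy-2,6,6-trimethylcyclohexanone by asymmetric conjugate borylation and oxidation. Its lithium enolate adds to dimethyl fumarate (C10–C9) and the new ester enolate is trapped by chloroacetaldehyde (C8–C7). Dehydration, desilylation with lactonisation, and chloride-to-bromide exchange follow.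
5. Ring order: ring A is present from the start, the temporary O1–C11 lactone ring is closed in step 5, and ring B is closed in the key step.

Key step: step 7

Assumption: the enantioselectivity of the CuCl–bisphosphine borylation on this 2-methyl enone is taken by analogy with unsubstituted cyclic enones; whichever ligand enantiomer is found to deliver the drawn product is used.

**Route**

Step 1
Reactants: 1 2,6,6-trimethylcyclohex-2-en-1-one
Product: 3 (3R)-3-hydroxy-2,6,6-trimethylcyclohexan-1-one (C2 epimers), via boronate 2 (not isolated)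
Conditions: CuCl (5 mol%), chiral 2,3-bis(tert-butylmethylphosphino)quinoxaline (6 mol%, enantiomer chosen for the 3R configuration of 2), NaOtBu (10 mol%), B2pin2, MeOH, THF, 0 °C to rt; then NaBO3·4H2O, THF/H2O, rt
Reagents that add atoms: bis(pinacolato)diboron, CC1(C)OB(OC1(C)C)B1OC(C)(C)C(C)(C)O1 (boryl group of 2); sodium perborate, [Na+].[Na+].O[B-]1(O)OO[B-](O)(O)OO1 (oxygen of the C3 hydroxyl)
Why: Copper-catalysed enantioselective conjugate borylation of the cyclic enone (the copper–boryl species adds to C3 and methanol protonates the copper enolate) followed by stereoretentive C–B oxidation, so that the chiral bisphosphine sets C3 (drimane C1) while C2 is formed as an epimer mixture that is erased when it becomes the enolate carbon.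

Step 2
Reactants: 3 (3R)-3-hydroxy-2,6,6-trimethylcyclohexan-1-one
Product: 4 (3R)-3-[(tert-butyldimethylsilyl)oxy]-2,6,6-trimethylcyclohexan-1-one (C2 epimers)
Conditions: TBSCl, imidazole, DMF, rt
Reagents that add atoms: tert-butyldimethylsilyl chloride, CC(C)(C)[Si](C)(C)Cl
Why: Standard silylation of the secondary alcohol gives a bulky ether that later shields one enolate face and is a poor enough leaving group to survive enolate formation.

Step 3
Reactants: 4 (3R)-3-[(tert-butyldimethylsilyl)oxy]-2,6,6-trimethylcyclohexan-1-one; 5 dimethyl fumarate; 6 chloroacetaldehyde (anhydrous monomer, freshly distilled)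
Product: 9 dimethyl 2-(2-chloro-1-hydroxyethyl)-3-[(1S,6R)-6-(tert-butyldimethylsilyloxy)-1,3,3-trimethyl-2-oxocyclohexyl]butanedioate (C9 as in the target; epimers at C7 and C8), via lithium enolate 7 (not isolated), via ester enolate 8 (not isolated)
Conditions: LiN(iPr)2, THF, −78 °C; 5, −78 °C; then 6, −78 °C; AcOH quench
Reagents that add atoms: none
Why: Three-component Michael–aldol sequence in which the tetrasubstituted lithium enolate 7 (kept at −78 °C so that β-elimination of silanolate does not compete) adds to the fumarate on the face anti to the neighbouring silyloxy group, which sets C10, through a closed lithium-bridged transition state (C12 carbonyl on lithium, C9–H over ring A, C11 ester antiperiplanar to the enolate double bond), which sets C9, and the ester enolate 8 so formed is intercepted at C8 by the aldehyde, the C7 and C8 centres being destroyed in step 4.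

Step 4
Reactants: 9 aldol adduct
Product: 11 dimethyl (2E,3R)-2-(2-chloroethylidene)-3-[(1S,6R)-6-(tert-butyldimethylsilyloxy)-1,3,3-trimethyl-2-oxocyclohexyl]butanedioate, via mesylate 10 (not isolated)
Conditions: MsCl, Et3N, CH2Cl2, 0 °C; then DBU, 0 °C to rt
Reagents that add atoms: methanesulfonyl chloride, CS(=O)(=O)Cl (sulfonate group of 10 only)
Why: Mesylation and E1cB elimination through the C8 ester enolate (aldol dehydration) give the conjugated enoate, the E isomer with C6 cis to C9 being the thermodynamic one, and either geometry would in any case converge on the same dienolate in step 7.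

Step 5
Reactants: 11 chloroethylidene keto diester
Product: 13 methyl (2E)-4-chloro-2-[(3R,3aS,7aR)-3a,5,5-trimethyl-2,4-dioxooctahydro-1-benzofuran-3-yl]but-2-enoate (O1–C11 γ-lactone trans-fused to ring A), via hydroxy diester 12 (not isolated)
Conditions: 48% aq. HF, MeCN, rt; then TsOH·H2O (10 mol%), PhMe, 60 °C
Reagents that add atoms: none
Why: Acidic desilylation followed by acid-catalysed transesterification, in which the C1 hydroxyl closes the five-membered lactone (5-exo-trig) onto the saturated C11 ester that it faces in the preferred C9–C10 rotamer rather than onto the conjugated, more distant C12 ester, acid being chosen over fluoride or base so that the β-hydroxy ketone does not undergo retro-aldol cleavage.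

Step 6
Reactants: 13 chloro lactone
Product: 14 methyl (2E)-4-bromo-2-[(3R,3aS,7aR)-3a,5,5-trimethyl-2,4-dioxooctahydro-1-benzofuran-3-yl]but-2-enoate
Conditions: LiBr (10 equiv), acetone, rt
Reagents that add atoms: lithium bromide, [Li+].[Br-]
Why: Finkelstein halide exchange (SN2 at the primary allylic carbon) gives the bromide needed for zinc insertion, and bringing the halogen in with the aldehyde avoids a radical allylic bromination that would not distinguish C6–H from the doubly activated C9–H.

Step 7
Reactants: 14 γ-bromo enoate keto lactone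
Product: 16 12-methyl ester 11,1β-lactone of 1β,5α-dihydroxydrim-7-ene-11,12-dioic acid (trans-fused rings A and B; 5α-OH; C7=C8), via allylzinc bromide 15 (not isolated)
Conditions: Zn dust (activated with 1,2-dibromoethane and Me3SiCl), THF, 0.01 M, slow addition at 45 °C; aq. NH4Cl
Reagents that add atoms: none
Why: Zinc inserts into the allylic C6–Br bond to give the allylzinc bromide 15, in equilibrium with its zinc dienolate (O–C12=C8–C7=C6), which adds through C6 to the C5 ketone; this is an intramolecular vinylogous Reformatsky (Barbier-type allylzinc) carbonyl addition, the closest known reaction being the γ-selective addition of zinc dienolates from 4-bromocrotonates to ketones. Ring B closes in the 6-exo-trig mode at the carbonyl with the reacting C6=C7 bond inside the ring (6-(enolendo)-exo-trig), whereas attack through C8 would give a cyclobutane and attack of C6 on the lactone carbonyl C11 would be a disfavoured 5-(enolendo)-exo-trig closure onto a much poorer electrophile. The one new stereocentre, C5, is controlled by the O1–C11 lactone: it holds C9 equatorial on ring A and C11 next to O1, hence C8 roughly anti to C1, so that C6 can only approach the C5 carbonyl from its β face and ends equatorial, the oxygen becoming the axial 5α-hydroxyl of a trans-fused decalin. The selectivity needed is therefore β-face (equatorial) attack against the intrinsic preference of such ketones for axial attack, which would give the cis-fused 5β-ol as in the ketols of Robinson annulations; that mode requires C11 anti to C1 and is out of reach while the lactone is closed. C9 and C10 are untouched, the E or Z geometry of the enoate is immaterial because the dienolate rotates about C7–C8, and the C7=C8 bond is regenerated in conjugation with C12. High dilution and slow addition favour ring closure over protonation or coupling of 15.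

Step 8
Reactants: 16 tricyclic hydroxy lactone ester
Product: 17 drim-7-ene-1β,5α,11,12-tetrol
Conditions: LiAlH4, THF, 0 °C to rt; aq. sodium potassium tartrate (KNaC4H4O6) work-up
Reagents that add atoms: none
Why: Hydride reduction of the lactone and 1,2-reduction of the conjugated ester release the C1 hydroxyl and the 11,12-diol in one operation without touching a stereocentre, the transient C11 aldehyde being reduced at once.

Step 9
Reactants: 17 drim-7-ene-1β,5α,11,12-tetrol
Product: 18 11,12-bis(triethylsilyloxy)drim-7-ene-1β,5α-diol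
Conditions: Et3SiCl (2.2 equiv), imidazole, CH2Cl2, −40 to 0 °C
Reagents that add atoms: chlorotriethylsilane, CC[Si](Cl)(CC)CC
Why: Chemoselective silylation, the two primary hydroxyls reacting far faster than the neopentylic secondary C1 hydroxyl and the tertiary C5 hydroxyl.

Step 10
Reactants: 19 (E)-4-hydroxycinnamic acid
Product: 21 (E)-3-[4-(tert-butyldimethylsilyloxy)phenyl]prop-2-enoic acid, via bis-silyl derivative 20 (not isolated)
Conditions: TBSCl (2.2 equiv), imidazole, DMF, rt; then AcOH, THF/H2O, rt
Reagents that add atoms: tert-butyldimethylsilyl chloride, CC(C)(C)[Si](C)(C)Cl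
Why: Exhaustive silylation followed by selective hydrolysis of the labile silyl ester leaves the aryl silyl ether and the free acid.

Step 11
Reactants: 18 11,12-bis(triethylsilyloxy)drim-7-ene-1β,5α-diol; 21 (E)-3-[4-(tert-butyldimethylsilyloxy)phenyl]prop-2-enoic acid
Product: 22 5α-hydroxy-11,12-bis(triethylsilyloxy)drim-7-en-1β-yl (E)-3-[4-(tert-butyldimethylsilyloxy)phenyl]prop-2-enoate
Conditions: EDC·HCl, DMAP, CH2Cl2, rt to 35 °C
Reagents that add atoms: none
Why: Steglich esterification of the equatorial secondary C1 hydroxyl, the tertiary C5 hydroxyl being inert and the E geometry of the cinnamate unaffected.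

Step 12
Reactants: 22 bis-silylated ester
Product: 23 5α,11,12-trihydroxydrim-7-en-1β-yl (E)-3-[4-(tert-butyldimethylsilyloxy)phenyl]prop-2-enoate
Conditions: PPTS (0.2 equiv), MeOH/CH2Cl2, 0 °C
Reagents that add atoms: none
Why: Mild acid methanolysis removes the two primary triethylsilyl ethers while the aryl tert-butyldimethylsilyl ether and the ester survive.

Step 13
Reactants: 23 11,12-diol
Product: 24 5α-hydroxy-11,12-dioxodrim-7-en-1β-yl (E)-3-[4-(tert-butyldimethylsilyloxy)phenyl]prop-2-enoate
Conditions: (COCl)2, DMSO, CH2Cl2, −78 °C; Et3N, −78 to −30 °C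
Reagents that add atoms: none
Why: Swern oxidation converts both primary alcohols into aldehydes, both alkoxysulfonium salts being formed before base is added so that no hydroxy aldehyde can close to a lactol, while the tertiary alcohol is untouched and the cold work-up avoids C9 epimerisation, as is usual for drim-7-ene-11,12-diols.

Step 14
Reactants: 24 silylated dialdehyde
Product: 25 (1R,4aR,8R,8aS)-7,8-diformyl-4a-hydroxy-4,4,8a-trimethyl-1,2,3,4,4a,5,8,8a-octahydronaphthalen-1-yl (E)-3-(4-hydroxyphenyl)prop-2-enoate (CNP0323926.1)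
Conditions: HF·pyridine, pyridine, THF, 0 °C
Reagents that add atoms: none
Why: Fluoride cleavage of the aryl silyl ether under buffered, slightly acidic conditions spares the base-sensitive dialdehyde (C9 epimerisation, retro-vinylogous aldol).

**Compound list**

1 | 2,6,6-trimethylcyclohex-2-en-1-one | CC1=CCCC(C)(C)C1=O | starting material
2 | (3R)-2,6,6-trimethyl-3-(4,4,5,5-tetramethyl-1,3,2-dioxaborolan-2-yl)cyclohexan-1-one (C2 epimers; formed in situ) | CC1(C)CC[C@@H](B2OC(C)(C)C(C)(C)O2)C(C)C1=O | intermediate
3 | (3R)-3-hydroxy-2,6,6-trimethylcyclohexan-1-one (C2 epimers) | CC1(C)CC[C@@H](O)C(C)C1=O | intermediate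
4 | (3R)-3-[(tert-butyldimethylsilyl)oxy]-2,6,6-trimethylcyclohexan-1-one (C2 epimers) | CC1(C)CC[C@@H](O[Si](C)(C)C(C)(C)C)C(C)C1=O | intermediate
5 | dimethyl fumarate | COC(=O)/C=C/C(=O)OC | starting material
6 | chloroacetaldehyde | ClCC=O | starting material
7 | lithium (3R)-3-[(tert-butyldimethylsilyl)oxy]-2,6,6-trimethylcyclohex-1-en-1-olate (formed in situ) | CC1(C)CC[C@@H](O[Si](C)(C)C(C)(C)C)C(C)=C1O[Li] | intermediate
8 | lithium ester enolate of the Michael adduct (C10–C9 bond formed, enolate at C8/C12; formed in situ) | CC1(C)CC[C@@H](O[Si](C)(C)C(C)(C)C)[C@](C)([C@@H](C(=O)OC)C=C(OC)O[Li])C1=O | intermediate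
9 | dimethyl 2-(2-chloro-1-hydroxyethyl)-3-[(1S,6R)-6-(tert-butyldimethylsilyloxy)-1,3,3-trimethyl-2-oxocyclohexyl]butanedioate (C9 as in the target; epimers at C7 and C8) | CC1(C)CC[C@@H](O[Si](C)(C)C(C)(C)C)[C@](C)([C@@H](C(=O)OC)C(C(=O)OC)C(O)CCl)C1=O | intermediate
10 | C7 methanesulfonate of 9 (formed in situ) | CC1(C)CC[C@@H](O[Si](C)(C)C(C)(C)C)[C@](C)([C@@H](C(=O)OC)C(C(=O)OC)C(OS(C)(=O)=O)CCl)C1=O | intermediate
11 | dimethyl (2E,3R)-2-(2-chloroethylidene)-3-[(1S,6R)-6-(tert-butyldimethylsilyloxy)-1,3,3-trimethyl-2-oxocyclohexyl]butanedioate | CC1(C)CC[C@@H](O[Si](C)(C)C(C)(C)C)[C@](C)([C@@H](C(=O)OC)/C(C(=O)OC)=C\CCl)C1=O | intermediate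
12 | dimethyl (2E,3R)-2-(2-chloroethylidene)-3-[(1S,6R)-6-hydroxy-1,3,3-trimethyl-2-oxocyclohexyl]butanedioate (formed in situ) | CC1(C)CC[C@@H](O)[C@](C)([C@@H](C(=O)OC)/C(C(=O)OC)=C\CCl)C1=O | intermediate
13 | methyl (2E)-4-chloro-2-[(3R,3aS,7aR)-3a,5,5-trimethyl-2,4-dioxooctahydro-1-benzofuran-3-yl]but-2-enoate | CC1(C)CC[C@H]2OC(=O)[C@@H](/C(C(=O)OC)=C\CCl)[C@]2(C)C1=O | intermediate
14 | methyl (2E)-4-bromo-2-[(3R,3aS,7aR)-3a,5,5-trimethyl-2,4-dioxooctahydro-1-benzofuran-3-yl]but-2-enoate (key-step precursor) | CC1(C)CC[C@H]2OC(=O)[C@@H](/C(C(=O)OC)=C\CBr)[C@]2(C)C1=O | intermediate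
15 | allylzinc bromide of 14 (C6–ZnBr, in equilibrium with the zinc dienolate; formed in situ) | CC1(C)CC[C@H]2OC(=O)[C@@H](/C(C(=O)OC)=C\C[Zn]Br)[C@]2(C)C1=O | intermediate
16 | 12-methyl ester 11,1β-lactone of 1β,5α-dihydroxydrim-7-ene-11,12-dioic acid (key-step product) | CC1(C)CC[C@H]2OC(=O)[C@H]3C(C(=O)OC)=CC[C@]1(O)[C@]23C | intermediate
17 | drim-7-ene-1β,5α,11,12-tetrol | CC1(C)CC[C@@H](O)[C@]2(C)[C@@H](CO)C(CO)=CC[C@@]12O | intermediate
18 | 11,12-bis(triethylsilyloxy)drim-7-ene-1β,5α-diol | CC1(C)CC[C@@H](O)[C@]2(C)[C@@H](CO[Si](CC)(CC)CC)C(CO[Si](CC)(CC)CC)=CC[C@@]12O | intermediate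
19 | (E)-4-hydroxycinnamic acid | O=C(O)/C=C/c1ccc(O)cc1 | starting material
20 | tert-butyldimethylsilyl (E)-3-[4-(tert-butyldimethylsilyloxy)phenyl]prop-2-enoate (formed in situ) | CC(C)(C)[Si](C)(C)OC(=O)/C=C/c1ccc(O[Si](C)(C)C(C)(C)C)cc1 | intermediate
21 | (E)-3-[4-(tert-butyldimethylsilyloxy)phenyl]prop-2-enoic acid | O=C(O)/C=C/c1ccc(O[Si](C)(C)C(C)(C)C)cc1 | intermediate
22 | 5α-hydroxy-11,12-bis(triethylsilyloxy)drim-7-en-1β-yl (E)-3-[4-(tert-butyldimethylsilyloxy)phenyl]prop-2-enoate | CC1(C)CC[C@@H](OC(=O)/C=C/c2ccc(O[Si](C)(C)C(C)(C)C)cc2)[C@]2(C)[C@@H](CO[Si](CC)(CC)CC)C(CO[Si](CC)(CC)CC)=CC[C@@]12O | intermediate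
23 | 5α,11,12-trihydroxydrim-7-en-1β-yl (E)-3-[4-(tert-butyldimethylsilyloxy)phenyl]prop-2-enoate | CC1(C)CC[C@@H](OC(=O)/C=C/c2ccc(O[Si](C)(C)C(C)(C)C)cc2)[C@]2(C)[C@@H](CO)C(CO)=CC[C@@]12O | intermediate
24 | 5α-hydroxy-11,12-dioxodrim-7-en-1β-yl (E)-3-[4-(tert-butyldimethylsilyloxy)phenyl]prop-2-enoate | CC1(C)CC[C@@H](OC(=O)/C=C/c2ccc(O[Si](C)(C)C(C)(C)C)cc2)[C@]2(C)[C@@H](C=O)C(C=O)=CC[C@@]12O | intermediate
25 | (1R,4aR,8R,8aS)-7,8-diformyl-4a-hydroxy-4,4,8a-trimethyl-1,2,3,4,4a,5,8,8a-octahydronaphthalen-1-yl (E)-3-(4-hydroxyphenyl)prop-2-enoate | CC1(C)CC[C@@H](OC(=O)/C=C/c2ccc(O)cc2)[C@]2(C)[C@@H](C=O)C(C=O)=CC[C@@]12O | target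

**Step count and risks**

Total step count: 14. Longest linear sequence: 13 steps (steps 1–9 and 11–14); step 10 is a one-step side branch.

Steps most likely to fail:

Step 7. The tethered allylzinc may not add to the doubly neopentylic C5 carbonyl: β-face approach between the axial C4 and C10 methyl groups is slow and the strained adduct can revert, so that protonation or reductive coupling of 15 takes over. Fallback: from 14, reductive removal of bromide with Zn in AcOH/THF (α-protonation of the dienolate) gives the deconjugated 2-vinyl ester F1. Me2AlCl in CH2Cl2 then promotes an intramolecular carbonyl–ene cyclisation (C6 to the activated C5 carbonyl, C8–H to oxygen, the alkene moving into conjugation with C12), which returns to 16 under the same lactone control of the ring fusion.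

Step 3. Conjugate addition of the hindered tetrasubstituted enolate may be slow, letting β-elimination of silanolate or oligomerisation of the fumarate compete, and the simple diastereoselectivity at C9 may be eroded. Fallback: from 4, the trimethylsilyl enol ether F2 (Me3SiOTf, Et3N, CH2Cl2) undergoes a Mukaiyama–Michael addition to 5 (TiCl4, CH2Cl2, −78 °C) to give the keto diester F3. F3 is deprotonated at its C8 methylene with LiN(iPr)2 and condensed with 6 to rejoin the route at 9. A C9 epimer carried through can be corrected once lactone 13 is in hand by kinetic protonation of its lactone enolate from the face away from the C10 methyl group, which gives the wanted epimer with C9–H facing the C5 carbonyl.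

Step 5. Ring closure may occur at the wrong carbonyl (six-membered lactone onto C12), or the free β-hydroxy ketone may suffer retro-aldol cleavage before it lactonises. Fallback: from 11, ester cleavage with Me3SnOH (1,2-dichloroethane, 80 °C) gives the diacid F4, and Ac2O closes the alkylidenesuccinic anhydride F5. Desilylation with HF·pyridine then lets the C1 hydroxyl open the anhydride at its non-conjugated C11 carbonyl (the usual regiochemistry of alkylidenesuccinic anhydrides) to give the lactone acid F6. Esterification of F6 with Me3SiCHN2 returns to 13.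

Further compounds
F1 | step 7 | methyl 2-[(3S,3aS,7aR)-3a,5,5-trimethyl-2,4-dioxooctahydro-1-benzofuran-3-yl]but-3-enoate (C8 epimers) | CC1(C)CC[C@H]2OC(=O)[C@@H](C(C=C)C(=O)OC)[C@]2(C)C1=O
F2 | step 3 | tert-butyldimethyl{[(1R)-2,4,4-trimethyl-3-(trimethylsilyloxy)cyclohex-2-en-1-yl]oxy}silane (trimethylsilyl enol ether of 4) | CC1(C)CC[C@@H](O[Si](C)(C)C(C)(C)C)C(C)=C1O[Si](C)(C)C
F3 | step 3 | dimethyl 2-[(1S,6R)-6-(tert-butyldimethylsilyloxy)-1,3,3-trimethyl-2-oxocyclohexyl]butanedioate (C9 as in the target) | CC1(C)CC[C@@H](O[Si](C)(C)C(C)(C)C)[C@](C)([C@@H](C(=O)OC)CC(=O)OC)C1=O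
F4 | step 5 | (2E,3R)-2-(2-chloroethylidene)-3-[(1S,6R)-6-(tert-butyldimethylsilyloxy)-1,3,3-trimethyl-2-oxocyclohexyl]butanedioic acid | CC1(C)CC[C@@H](O[Si](C)(C)C(C)(C)C)[C@](C)([C@@H](C(=O)O)/C(C(=O)O)=C\CCl)C1=O
F5 | step 5 | cyclic anhydride of F4 ((E)-3-(2-chloroethylidene)-4-substituted oxolane-2,5-dione) | CC1(C)CC[C@@H](O[Si](C)(C)C(C)(C)C)[C@](C)([C@H]2C(=O)OC(=O)/C2=C/CCl)C1=O
F6 | step 5 | (2E)-4-chloro-2-[(3R,3aS,7aR)-3a,5,5-trimethyl-2,4-dioxooctahydro-1-benzofuran-3-yl]but-2-enoic acid | CC1(C)CC[C@H]2OC(=O)[C@@H](/C(C(=O)O)=C\CCl)[C@]2(C)C1=O
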